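**Plan**

1. Retrosynthesis cuts C8–C9 and C11–C12 (two Julia–Kocienski olefinations, then one diimide reduction). In the ring fragment it cuts the C6–O1 bond of the 1,2-dioxane, the C3–O2 bond and C2–C3; in the chain fragment it cuts the C14–OOH bond.
2. Enabling feature: C6 of the dioxane (ring atoms O1, O2, C3, C4, C5, C6) is fully substituted, carrying O1, a methyl group and the two-carbon arm C7–C8. That is what a 2,2-disubstituted oxetane leaves when opened at its tertiary carbon, and C14 (O, methyl, arm C13–C12) repeats the pattern.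
3. Forward, ring fragment: (R)-linalool → oxetane; ozonolysis; anti-crotylboration (the vinyl group is the latent C1 carboxyl); C3 mesylate displaced by a capped hydroperoxide; the freed C3–OOH opens the oxetane and closes the only ring; vinyl → CO2Me, C8–OH → CHO.
4. Forward, chain fragment: the same oxetane is opened by H2O2 at C14, capped and oxidized to the C12 aldehyde, joined to a C9–C11 sulfone/thioether reagent, and the thioether is oxidized to the C9 sulfone. Union with the ring aldehyde, diimide and removal of the cap finish the synthesis.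
5. Stereochemistry: C6 and C14 come from (R)-linalool, each inverted once in an oxetane opening. C2 and C3 come from the reagent-controlled (E)-crotylboration, C3 then being inverted in the displacement. C10 comes from (S)-3-bromo-2-methylpropan-1-ol.

Key step: step 9

Remark: atoms are numbered C1 (ester carbon) to C18 along the chain; PT = 1-phenyl-1H-tetrazol-5-yl; commercial (S)-3-bromo-2-methylpropan-1-ol is taken as the source of C9–C11.

**Steps**

Step 1
Reactants: 1 (R)-linalool
Product: 3 (3R)-3,7-dimethyloct-6-ene-1,3-diol, via B-alkyl-9-BBN adduct 2 (not isolated)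
Conditions: 9-BBN (2.2 equiv), THF, 0 °C → rt; then NaOH, 30% H2O2, 0 °C → rt
Reagents that add atoms: hydrogen peroxide, OO
Why: Hydroboration–oxidation, in which 9-BBN adds to the monosubstituted vinyl group far faster than to the trisubstituted C=C and places boron on the terminal carbon, so that alkaline peroxide should give the primary alcohol while the tertiary carbinol stereocentre is untouched.

Step 2
Reactants: 3 (3R)-3,7-dimethyloct-6-ene-1,3-diol
Product: 5 (2R)-2-methyl-2-(4-methylpent-3-en-1-yl)oxetane, via primary monotosylate 4 (not isolated)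
Conditions: n-BuLi (1.0 equiv), THF, 0 °C; TsCl (1.0 equiv); then n-BuLi (1.0 equiv), 0 → 60 °C
Reagents that add atoms: none
Why: Williamson-type 4-exo-tet etherification, in which the primary hydroxyl is tosylated selectively and the tertiary alkoxide displaces it, so the C–O bond at the stereocentre is never broken and its configuration is retained.

Step 3
Reactants: 5 (2R)-2-methyl-2-(4-methylpent-3-en-1-yl)oxetane
Product: 6 3-[(2R)-2-methyloxetan-2-yl]propanal
Conditions: O3, pyridine (3 equiv), CH2Cl2, −78 °C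
Reagents that add atoms: ozone, [O-][O+]=O
Why: Ozonolysis with pyridine present to break down the carbonyl oxide should cleave the only C=C directly to the aldehyde and acetone without a separate reduction, the oxetane being inert to ozone.

Step 4
Reactants: 6 3-[(2R)-2-methyloxetan-2-yl]propanal; 7 trans-but-2-ene
Product: 9 (3R,4S)-4-methyl-1-[(2R)-2-methyloxetan-2-yl]hex-5-en-3-ol, via diisopinocampheylborinate 8 (not isolated)
Conditions: 7, KOtBu, n-BuLi, THF, −78 → −45 °C; (−)-Ipc2BOMe, −78 °C; BF3·OEt2 (1.0 equiv per boron); then 6, −78 °C; NaOH, 30% H2O2, 0 °C → rt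
Reagents that add atoms: none
Why: Brown crotylboration through a closed chair transition state, in which the (E)-crotyl geometry gives the 3,4-anti relationship and the isopinocampheyl groups derived from (+)-α-pinene direct addition to the aldehyde face that gives the (3R) carbinol, so that C2 and (before its later inversion) C3 of the target are set here; BF3·OEt2 is limited to one equivalent per boron so that no free Lewis acid meets the oxetane.

Step 5
Reactants: 9 (3R,4S)-4-methyl-1-[(2R)-2-methyloxetan-2-yl]hex-5-en-3-ol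
Product: 10 (3R,4S)-4-methyl-1-[(2R)-2-methyloxetan-2-yl]hex-5-en-3-yl methanesulfonate
Conditions: MsCl, Et3N, CH2Cl2, −10 → 0 °C
Reagents that add atoms: methanesulfonyl chloride, CS(=O)(=O)Cl
Why: O-Sulfonylation of the secondary alcohol leaves the carbinol configuration unchanged and gives a leaving group that, unlike a triflate, should not be displaced by the oxetane oxygen on standing.

Step 6
Reactants: 11 2,3-dimethylbut-2-ene
Product: 12 2-methoxyprop-2-yl hydroperoxide
Conditions: O3, MeOH/CH2Cl2, −78 °C; kept and used as a titrated solution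
Reagents that add atoms: ozone, [O-][O+]=O; methanol, CO
Why: Ozonolysis of a tetrasubstituted alkene in methanol, in which the carbonyl oxide (acetone O-oxide) is trapped by the solvent to give the α-methoxy hydroperoxide, a capped form of hydrogen peroxide.

Step 7
Reactants: 10 (3R,4S)-4-methyl-1-[(2R)-2-methyloxetan-2-yl]hex-5-en-3-yl methanesulfonate; 12 2-methoxyprop-2-yl hydroperoxide
Product: 13 (2R)-2-[(3S,4S)-3-[(2-methoxypropan-2-yl)peroxy]-4-methylhex-5-en-1-yl]-2-methyloxetane
Conditions: 12 (3 equiv), CsOH·H2O (2.5 equiv), DMF, 0 °C → rt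
Reagents that add atoms: none
Why: SN2 alkylation of CsOOC(CH3)2OCH3 (an α-effect nucleophile of low basicity) by the secondary mesylate in a dipolar aprotic solvent should invert C3 to the configuration of the target, while the ketal cap prevents a second alkylation and base-induced decomposition of the product.

Step 8
Reactants: 13 (2R)-2-[(3S,4S)-3-[(2-methoxypropan-2-yl)peroxy]-4-methylhex-5-en-1-yl]-2-methyloxetane
Product: 14 (2R)-2-[(3S,4S)-3-hydroperoxy-4-methylhex-5-en-1-yl]-2-methyloxetane
Conditions: AcOH/THF/H2O (4:2:1), rt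
Reagents that add atoms: none
Why: Mild acid hydrolysis of the monoperoxyketal frees the secondary hydroperoxide without breaking the C3–O bond, and dilute acetic acid should not open the oxetane.

Step 9
Reactants: 14 (2R)-2-[(3S,4S)-3-hydroperoxy-4-methylhex-5-en-1-yl]-2-methyloxetane
Product: 15 2-[(3S,6S)-6-[(2S)-but-3-en-2-yl]-3-methyl-1,2-dioxan-3-yl]ethan-1-ol
Conditions: Me3SiOTf (0.2 equiv), CH2Cl2, −78 → −30 °C; aq. NaHCO3 quench
Reagents that add atoms: none
Why: Me3SiOTf (or the triflic acid it releases) coordinates the oxetane oxygen, and the terminal oxygen of the C3 hydroperoxide attacks the tertiary ring carbon C6 from the side opposite the departing oxygen, so that the C6–O1 bond forms as the oxetane C–O bond breaks and the freed oxygen becomes the C8 hydroxyl. The closest known reaction type is the Lewis-acid-promoted intramolecular opening of 2,2-disubstituted oxetanes by hydroperoxides to give 1,2-dioxolanes and 1,2-dioxanes. The 1,2-dioxane closes in the 6-exo-tet mode. The new C6 stereocentre arises by inversion of the oxetane carbon that came unchanged from (R)-linalool, while C2 and C3 are spectators. The step needs regioselectivity for C6 over C8 and a displacement concerted enough to be stereospecific: attack at the tertiary carbon is favoured because it bears the developing positive charge and leads to a six- instead of an eight-membered ring, and sub-stoichiometric acid at low temperature in a non-ionizing solvent should keep a free tertiary cation (and with it loss of configuration or Hock-type cleavage) from forming.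

Step 10
Reactants: 15 2-[(3S,6S)-6-[(2S)-but-3-en-2-yl]-3-methyl-1,2-dioxan-3-yl]ethan-1-ol
Product: 17 (2R)-2-[(3S,6S)-6-(2-hydroxyethyl)-6-methyl-1,2-dioxan-3-yl]propanoic acid, via C1 aldehyde 16 (not isolated)
Conditions: O3, MeCN/H2O (9:1), 0 °C; then NaClO2, NaH2PO4, 0 °C → rt
Reagents that add atoms: ozone, [O-][O+]=O; water, O; sodium chlorite, [Na+].[O-]Cl=O
Why: Ozonolysis in aqueous acetonitrile gives the aldehyde directly because water intercepts the carbonyl oxide, and Pinnick chlorite oxidation in the same flask should convert it to the acid without isolating the epimerizable α-methyl-β-peroxy aldehyde, the dioxane O–O bond and the primary alcohol being inert to both oxidants.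

Step 11
Reactants: 17 (2R)-2-[(3S,6S)-6-(2-hydroxyethyl)-6-methyl-1,2-dioxan-3-yl]propanoic acid
Product: 18 methyl (2R)-2-[(3S,6S)-6-(2-hydroxyethyl)-6-methyl-1,2-dioxan-3-yl]propanoate
Conditions: Me3SiCHN2, toluene/MeOH (4:1), 0 °C
Reagents that add atoms: (trimethylsilyl)diazomethane, C[Si](C)(C)C=[N+]=[N-]
Why: Esterification with (trimethylsilyl)diazomethane and methanol is a base-free O-methylation of the acid, so neither C2 nor the β-peroxy linkage is put at risk and the primary alcohol should not react.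

Step 12
Reactants: 18 methyl (2R)-2-[(3S,6S)-6-(2-hydroxyethyl)-6-methyl-1,2-dioxan-3-yl]propanoate
Product: 19 methyl (2R)-2-[(3S,6S)-6-methyl-6-(2-oxoethyl)-1,2-dioxan-3-yl]propanoate
Conditions: Dess–Martin periodinane, NaHCO3, CH2Cl2, 0 °C
Reagents that add atoms: none
Why: Dess–Martin oxidation under bicarbonate buffering converts the primary alcohol to the aldehyde under neutral conditions that should leave the peroxide and the ester α-stereocentre alone.

Step 13
Reactants: 5 (2R)-2-methyl-2-(4-methylpent-3-en-1-yl)oxetane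
Product: 20 (3S)-3-hydroperoxy-3,7-dimethyloct-6-en-1-ol
Conditions: anhydrous H2O2 in Et2O (10 equiv), Me3SiOTf (0.1 equiv), −78 → 0 °C
Reagents that add atoms: hydrogen peroxide, OO
Why: Lewis-acid-promoted intermolecular opening of a 2,2-disubstituted oxetane by hydrogen peroxide takes place at the tertiary carbon with inversion, which turns the linalool-derived centre into C14 of the target with its hydroperoxide, while the isolated trisubstituted alkene should not react with cold anhydrous H2O2.

Step 14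
Reactants: 20 (3S)-3-hydroperoxy-3,7-dimethyloct-6-en-1-ol
Product: 21 (3S)-3-[(2-methoxypropan-2-yl)peroxy]-3,7-dimethyloct-6-en-1-ol
Conditions: 2-methoxypropene (1.1 equiv), PPTS (cat.), CH2Cl2, −20 °C
Reagents that add atoms: 2-methoxypropene, COC(C)=C
Why: Acid-catalysed peroxyketalization, in which the more acidic α-effect OOH group adds to the enol ether faster than the primary alcohol, so that one equivalent at low temperature should cap only the hydroperoxide.

Step 15
Reactants: 21 (3S)-3-[(2-methoxypropan-2-yl)peroxy]-3,7-dimethyloct-6-en-1-ol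
Product: 22 (3S)-3-[(2-methoxypropan-2-yl)peroxy]-3,7-dimethyloct-6-enal
Conditions: Dess–Martin periodinane, pyridine, CH2Cl2, 0 °C
Reagents that add atoms: none
Why: Dess–Martin oxidation buffered with pyridine gives the β-peroxy aldehyde without free acid that would strip the peroxyketal, and the tertiary peroxide has no α-hydrogen through which it could fragment.

Step 16
Reactants: 23 (S)-3-bromo-2-methylpropan-1-ol
Product: 24 (2S)-2-methyl-3-[(1-phenyl-1H-tetrazol-5-yl)sulfanyl]propan-1-ol
Conditions: 1-phenyl-1H-tetrazole-5-thiol, K2CO3, acetone, rt → 50 °C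
Reagents that add atoms: 1-phenyl-1H-tetrazole-5-thiol, Sc1nnnn1-c1ccccc1
Why: SN2 thioetherification, in which the soft tetrazolethiolate displaces the primary bromide one carbon away from the stereocentre, which is therefore unchanged.

Step 17
Reactants: 24 (2S)-2-methyl-3-[(1-phenyl-1H-tetrazol-5-yl)sulfanyl]propan-1-ol
Product: 25 (2S)-2-methyl-3-[(1-phenyl-1H-tetrazol-5-yl)sulfonyl]propan-1-ol
Conditions: (NH4)6Mo7O24·4H2O (10 mol %), 30% H2O2, EtOH, 0 °C → rt
Reagents that add atoms: hydrogen peroxide, OO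
Why: (NH4)6Mo7O24-catalysed oxidation of the sulfide with H2O2 should stop at the sulfone and leave the primary alcohol untouched.

Step 18
Reactants: 25 (2S)-2-methyl-3-[(1-phenyl-1H-tetrazol-5-yl)sulfonyl]propan-1-ol
Product: 26 5-{[(2S)-2-methyl-3-[(1-phenyl-1H-tetrazol-5-yl)sulfonyl]propyl]sulfanyl}-1-phenyl-1H-tetrazole
Conditions: 1-phenyl-1H-tetrazole-5-thiol, PPh3, DIAD, THF, 0 °C → rt
Reagents that add atoms: 1-phenyl-1H-tetrazole-5-thiol, Sc1nnnn1-c1ccccc1
Why: Mitsunobu thioetherification of the primary alcohol with the acidic thiol installs the second sulfur as a thioether, giving a reagent whose sulfone end (C11) can be metalated while the sulfide end (C9) waits to be oxidized later.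

Step 19
Reactants: 26 5-{[(2S)-2-methyl-3-[(1-phenyl-1H-tetrazol-5-yl)sulfonyl]propyl]sulfanyl}-1-phenyl-1H-tetrazole; 22 (3S)-3-[(2-methoxypropan-2-yl)peroxy]-3,7-dimethyloct-6-enal
Product: 27 5-{[(2R,3E,6S)-6-[(2-methoxypropan-2-yl)peroxy]-2,6,10-trimethylundeca-3,9-dien-1-yl]sulfanyl}-1-phenyl-1H-tetrazole
Conditions: 26, KN(SiMe3)2, THF, −78 °C; then 22, −78 → −20 °C
Reagents that add atoms: none
Why: Julia–Kocienski olefination, in which only the sulfone-flanked CH2 is deprotonated, the anion should add to the aldehyde faster than it enolizes it, and Smiles rearrangement with loss of SO2 and the tetrazolone gives the C11=C12 alkene, whose geometry (expected mainly E) is irrelevant because it is saturated later.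

Step 20
Reactants: 27 5-{[(2R,3E,6S)-6-[(2-methoxypropan-2-yl)peroxy]-2,6,10-trimethylundeca-3,9-dien-1-yl]sulfanyl}-1-phenyl-1H-tetrazole
Product: 28 5-{[(2R,3E,6S)-6-[(2-methoxypropan-2-yl)peroxy]-2,6,10-trimethylundeca-3,9-dien-1-yl]sulfonyl}-1-phenyl-1H-tetrazole
Conditions: (NH4)6Mo7O24·4H2O (10 mol %), 30% H2O2, EtOH/THF, 0 °C
Reagents that add atoms: hydrogen peroxide, OO
Why: (NH4)6Mo7O24-catalysed H2O2 oxidation of the thioether to the sulfone is the usual way to make phenyltetrazolyl sulfones in the presence of isolated di- and trisubstituted alkenes, and run cold and stopped at full conversion it should spare the peroxyketal and the C17=C18 bond.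

Step 21
Reactants: 28 5-{[(2R,3E,6S)-6-[(2-methoxypropan-2-yl)peroxy]-2,6,10-trimethylundeca-3,9-dien-1-yl]sulfonyl}-1-phenyl-1H-tetrazole; 19 methyl (2R)-2-[(3S,6S)-6-methyl-6-(2-oxoethyl)-1,2-dioxan-3-yl]propanoate
Product: 29 methyl (2R)-2-[(3S,6S)-6-[(2E,4S,5E,8S)-8-[(2-methoxypropan-2-yl)peroxy]-4,8,12-trimethyltrideca-2,5,11-trien-1-yl]-6-methyl-1,2-dioxan-3-yl]propanoate
Conditions: 28, KN(SiMe3)2, THF, −78 °C; then 19, −78 → −20 °C
Reagents that add atoms: none
Why: Second Julia–Kocienski olefination, in which the pre-formed sulfonyl anion (too weak a base to deprotonate the ester α-carbon) should add to the ring aldehyde and collapse to the C8=C9 alkene, joining C1–C8 to C9–C18 without touching a stereocentre.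

Step 22
Reactants: 29 methyl (2R)-2-[(3S,6S)-6-[(2E,4S,5E,8S)-8-[(2-methoxypropan-2-yl)peroxy]-4,8,12-trimethyltrideca-2,5,11-trien-1-yl]-6-methyl-1,2-dioxan-3-yl]propanoate
Product: 30 methyl (2R)-2-[(3S,6R)-6-[(4S,8R)-8-[(2-methoxypropan-2-yl)peroxy]-4,8,12-trimethyltridec-11-en-1-yl]-6-methyl-1,2-dioxan-3-yl]propanoate
Conditions: 2-nitrobenzenesulfonylhydrazide (NBSH), Et3N, CH2Cl2, rt, added in portions
Reagents that add atoms: none
Why: Diimide reduction (concerted syn transfer of H2 from HN=NH generated from NBSH) should saturate the two 1,2-disubstituted alkenes well before the trisubstituted C17=C18 bond and, unlike catalytic hydrogenation, does not cleave O–O bonds, the reagent being dosed until the disubstituted alkenes are consumed.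

Step 23
Reactants: 30 methyl (2R)-2-[(3S,6R)-6-[(4S,8R)-8-[(2-methoxypropan-2-yl)peroxy]-4,8,12-trimethyltridec-11-en-1-yl]-6-methyl-1,2-dioxan-3-yl]propanoate
Product: 31 methyl (2R)-2-[(3S,6R)-6-[(4R,8R)-8-hydroperoxy-4,8,12-trimethyltridec-11-en-1-yl]-6-methyl-1,2-dioxan-3-yl]propanoate
Conditions: AcOH/THF/H2O (4:2:1), rt
Reagents that add atoms: none
Why: Mild acid hydrolysis of the monoperoxyketal releases the tertiary C14 hydroperoxide, and the β-peroxy ester, the dioxane and the alkene should be stable to dilute acetic acid.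

**Compound list**

1 | (R)-linalool, (3R)-3,7-dimethylocta-1,6-dien-3-ol | CC(C)=CCC[C@](C)(C=C)O | starting material
2 | 9-[(3S)-3-hydroxy-3,7-dimethyloct-6-en-1-yl]-9-borabicyclo[3.3.1]nonane | CC(C)=CCC[C@](C)(CCB1C2CCCC1CCC2)O | intermediate
3 | (3R)-3,7-dimethyloct-6-ene-1,3-diol | CC(C)=CCC[C@](C)(CCO)O | intermediate
4 | (3R)-3-hydroxy-3,7-dimethyloct-6-en-1-yl 4-methylbenzenesulfonate | CC(C)=CCC[C@](C)(CCOS(=O)(=O)c1ccc(C)cc1)O | intermediate
5 | (2R)-2-methyl-2-(4-methylpent-3-en-1-yl)oxetane | CC(C)=CCC[C@]1(C)CCO1 | intermediate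
6 | 3-[(2R)-2-methyloxetan-2-yl]propanal | O=CCC[C@]1(C)CCO1 | intermediate
7 | trans-but-2-ene | C/C=C/C | starting material
8 | (3R,4S)-4-methyl-1-[(2R)-2-methyloxetan-2-yl]hex-5-en-3-yl bis[(1R,2S,3R,5R)-isopinocampheyl]borinate | C=C[C@H](C)[C@H](OB([C@@H]1C[C@@H]2C[C@H]([C@H]1C)C2(C)C)[C@@H]1C[C@@H]2C[C@H]([C@H]1C)C2(C)C)CC[C@]1(C)CCO1 | intermediate
9 | (3R,4S)-4-methyl-1-[(2R)-2-methyloxetan-2-yl]hex-5-en-3-ol | C=C[C@H](C)[C@H](O)CC[C@]1(C)CCO1 | intermediate
10 | (3R,4S)-4-methyl-1-[(2R)-2-methyloxetan-2-yl]hex-5-en-3-yl methanesulfonate | C=C[C@H](C)[C@H](OS(C)(=O)=O)CC[C@]1(C)CCO1 | intermediate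
11 | 2,3-dimethylbut-2-ene | CC(C)=C(C)C | starting material
12 | 2-methoxyprop-2-yl hydroperoxide (2-hydroperoxy-2-methoxypropane) | COC(C)(C)OO | intermediate
13 | (2R)-2-[(3S,4S)-3-[(2-methoxypropan-2-yl)peroxy]-4-methylhex-5-en-1-yl]-2-methyloxetane | C=C[C@H](C)[C@@H](OOC(C)(C)OC)CC[C@]1(C)CCO1 | intermediate
14 | (2R)-2-[(3S,4S)-3-hydroperoxy-4-methylhex-5-en-1-yl]-2-methyloxetane | C=C[C@H](C)[C@@H](OO)CC[C@]1(C)CCO1 | intermediate
15 | 2-[(3S,6S)-6-[(2S)-but-3-en-2-yl]-3-methyl-1,2-dioxan-3-yl]ethan-1-ol | C=C[C@H](C)[C@@H]1CC[C@@](C)(CCO)OO1 | intermediate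
16 | (2R)-2-[(3S,6S)-6-(2-hydroxyethyl)-6-methyl-1,2-dioxan-3-yl]propanal | O=C[C@H](C)[C@@H]1CC[C@@](C)(CCO)OO1 | intermediate
17 | (2R)-2-[(3S,6S)-6-(2-hydroxyethyl)-6-methyl-1,2-dioxan-3-yl]propanoic acid | OC(=O)[C@H](C)[C@@H]1CC[C@@](C)(CCO)OO1 | intermediate
18 | methyl (2R)-2-[(3S,6S)-6-(2-hydroxyethyl)-6-methyl-1,2-dioxan-3-yl]propanoate | COC(=O)[C@H](C)[C@@H]1CC[C@@](C)(CCO)OO1 | intermediate
19 | methyl (2R)-2-[(3S,6S)-6-methyl-6-(2-oxoethyl)-1,2-dioxan-3-yl]propanoate | COC(=O)[C@H](C)[C@@H]1CC[C@@](C)(CC=O)OO1 | intermediate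
20 | (3S)-3-hydroperoxy-3,7-dimethyloct-6-en-1-ol | OCC[C@](C)(CCC=C(C)C)OO | intermediate
21 | (3S)-3-[(2-methoxypropan-2-yl)peroxy]-3,7-dimethyloct-6-en-1-ol | OCC[C@](C)(CCC=C(C)C)OOC(C)(C)OC | intermediate
22 | (3S)-3-[(2-methoxypropan-2-yl)peroxy]-3,7-dimethyloct-6-enal | O=CC[C@](C)(CCC=C(C)C)OOC(C)(C)OC | intermediate
23 | (S)-3-bromo-2-methylpropan-1-ol | OC[C@H](C)CBr | starting material
24 | (2S)-2-methyl-3-[(1-phenyl-1H-tetrazol-5-yl)sulfanyl]propan-1-ol | OC[C@H](C)CSc1nnnn1-c1ccccc1 | intermediate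
25 | (2S)-2-methyl-3-[(1-phenyl-1H-tetrazol-5-yl)sulfonyl]propan-1-ol | OC[C@H](C)CS(=O)(=O)c1nnnn1-c1ccccc1 | intermediate
26 | 5-{[(2S)-2-methyl-3-[(1-phenyl-1H-tetrazol-5-yl)sulfonyl]propyl]sulfanyl}-1-phenyl-1H-tetrazole | c1ccccc1-n1nnnc1SC[C@H](C)CS(=O)(=O)c1nnnn1-c1ccccc1 | intermediate
27 | 5-{[(2R,3E,6S)-6-[(2-methoxypropan-2-yl)peroxy]-2,6,10-trimethylundeca-3,9-dien-1-yl]sulfanyl}-1-phenyl-1H-tetrazole | c1ccccc1-n1nnnc1SC[C@H](C)/C=C/C[C@](C)(CCC=C(C)C)OOC(C)(C)OC | intermediate
28 | 5-{[(2R,3E,6S)-6-[(2-methoxypropan-2-yl)peroxy]-2,6,10-trimethylundeca-3,9-dien-1-yl]sulfonyl}-1-phenyl-1H-tetrazole | c1ccccc1-n1nnnc1S(=O)(=O)C[C@H](C)/C=C/C[C@](C)(CCC=C(C)C)OOC(C)(C)OC | intermediate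
29 | methyl (2R)-2-[(3S,6S)-6-[(2E,4S,5E,8S)-8-[(2-methoxypropan-2-yl)peroxy]-4,8,12-trimethyltrideca-2,5,11-trien-1-yl]-6-methyl-1,2-dioxan-3-yl]propanoate | COC(=O)[C@H](C)[C@@H]1CC[C@@](C)(C/C=C/[C@H](C)/C=C/C[C@](C)(CCC=C(C)C)OOC(C)(C)OC)OO1 | intermediate
30 | methyl (2R)-2-[(3S,6R)-6-[(4S,8R)-8-[(2-methoxypropan-2-yl)peroxy]-4,8,12-trimethyltridec-11-en-1-yl]-6-methyl-1,2-dioxan-3-yl]propanoate | COC(=O)[C@H](C)[C@@H]1CC[C@@](C)(CCC[C@H](C)CCC[C@](C)(CCC=C(C)C)OOC(C)(C)OC)OO1 | intermediate
31 | methyl (2R)-2-[(3S,6R)-6-[(4R,8R)-8-hydroperoxy-4,8,12-trimethyltridec-11-en-1-yl]-6-methyl-1,2-dioxan-3-yl]propanoate | COC(=O)[C@H](C)[C@@H]1CC[C@@](C)(CCC[C@H](C)CCC[C@](C)(CCC=C(C)C)OO)OO1 | target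

**Step count, longest linear sequence and risks**

Total: 23 steps. Longest linear sequence: 14 steps (steps 1–5, 7–12 and 21–23).

Risk 1, step 7. The bimolecular substitution at the branched secondary carbon may be outrun by base-induced elimination, because the hydrogen on C2 next to the leaving group is allylic and elimination gives a conjugated diene. The fallback sets out from 9 and comes back at 18. The vinyl group of 9 is cleaved before the substitution (O3, CH2Cl2/MeOH, −78 °C; NaBH4) to give the 1,3-diol F1. Its primary hydroxyl is silylated (t-BuMe2SiCl, imidazole) to the primary silyl ether F2, and the secondary hydroxyl is mesylated to the silyl ether mesylate F3. Displacement with 12 and CsOH in DMF gives the inverted silyl ether peroxyketal F4, whose leaving group no longer has an allylic hydrogen beside it. Bu4NF frees the primary alcohol F5, which is oxidized (TEMPO, NaClO2, catalytic NaOCl, pH 6.7 buffer) to the peroxyketal acid F6 and methylated with Me3SiCHN2 to the peroxyketal methyl ester F7. Aqueous acetic acid then gives the hydroperoxy ester F8, and the oxetane-opening cyclization of step 9, run on F8, should give 18 directly.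

Risk 2, step 9. The activated oxetane may ionize to a free tertiary cation before the peroxide oxygen arrives, which would erode the configuration at C6 and open elimination or Hock-type cleavage pathways. The fallback sets out from 10 and comes back at 15, making the same two C–O bonds in the opposite order. Mesylate 10 is treated with anhydrous H2O2 and Me3SiOTf as in step 13, so that the oxetane is opened intermolecularly at C6 with inversion to the hydroperoxy alcohol mesylate F9. Cs2CO3 in DMF then lets the tertiary hydroperoxide displace the C3 mesylate (6-exo-tet, inversion at C3) to give 15.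

Risk 3, step 20. During the sulfur oxidation the electron-rich C17=C18 bond may be epoxidized, or the peroxyketal may be lost in the acidic peroxide medium. The fallback sets out from 23 and comes back at 29. The two olefinations are run in the opposite order, so that sulfur is oxidized on a molecule that carries neither the peroxyketal nor the trisubstituted alkene. Bromo alcohol 23 is taken through the operations of steps 16–18 in the order Mitsunobu thioetherification, (NH4)6Mo7O24/H2O2 oxidation, and bromide displacement with the thiol and K2CO3. This gives the bromo sulfide F10, the bromo sulfone F11 and the enantiomeric sulfone–thioether reagent F12, in which the sulfone now sits on C9. The anion of F12 (KN(SiMe3)2, −78 °C) adds to ring aldehyde 19 to give the C8=C9 alkene thioether F13, which is oxidized with (NH4)6Mo7O24/H2O2 to the ring sulfone F14. F14 is metalated with LiN(SiMe3)2 at −78 °C in the presence of aldehyde 22, so that the sulfonyl anion is trapped as it forms, to give triene 29.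

**Further compounds**

F1 | step 7 | (2S,3R)-2-methyl-5-[(2R)-2-methyloxetan-2-yl]pentane-1,3-diol | OC[C@H](C)[C@H](O)CC[C@]1(C)CCO1
F2 | step 7 | (2S,3R)-1-[(tert-butyldimethylsilyl)oxy]-2-methyl-5-[(2R)-2-methyloxetan-2-yl]pentan-3-ol | CC(C)(C)[Si](C)(C)OC[C@H](C)[C@H](O)CC[C@]1(C)CCO1
F3 | step 7 | (2S,3R)-1-[(tert-butyldimethylsilyl)oxy]-2-methyl-5-[(2R)-2-methyloxetan-2-yl]pentan-3-yl methanesulfonate | CC(C)(C)[Si](C)(C)OC[C@H](C)[C@H](OS(C)(=O)=O)CC[C@]1(C)CCO1
F4 | step 7 | tert-butyl{[(2S,3S)-3-[(2-methoxypropan-2-yl)peroxy]-2-methyl-5-[(2R)-2-methyloxetan-2-yl]pentyl]oxy}dimethylsilane | CC(C)(C)[Si](C)(C)OC[C@H](C)[C@@H](OOC(C)(C)OC)CC[C@]1(C)CCO1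
F5 | step 7 | (2S,3S)-3-[(2-methoxypropan-2-yl)peroxy]-2-methyl-5-[(2R)-2-methyloxetan-2-yl]pentan-1-ol | OC[C@H](C)[C@@H](OOC(C)(C)OC)CC[C@]1(C)CCO1
F6 | step 7 | (2R,3S)-3-[(2-methoxypropan-2-yl)peroxy]-2-methyl-5-[(2R)-2-methyloxetan-2-yl]pentanoic acid | OC(=O)[C@H](C)[C@@H](OOC(C)(C)OC)CC[C@]1(C)CCO1
F7 | step 7 | methyl (2R,3S)-3-[(2-methoxypropan-2-yl)peroxy]-2-methyl-5-[(2R)-2-methyloxetan-2-yl]pentanoate | COC(=O)[C@H](C)[C@@H](OOC(C)(C)OC)CC[C@]1(C)CCO1
F8 | step 7 | methyl (2R,3S)-3-hydroperoxy-2-methyl-5-[(2R)-2-methyloxetan-2-yl]pentanoate | COC(=O)[C@H](C)[C@@H](OO)CC[C@]1(C)CCO1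
F9 | step 9 | (3S,6R,7S)-3-hydroperoxy-1-hydroxy-3,7-dimethylnon-8-en-6-yl methanesulfonate | C=C[C@H](C)[C@H](OS(C)(=O)=O)CC[C@@](C)(CCO)OO
F10 | step 20 | 5-{[(2S)-3-bromo-2-methylpropyl]sulfanyl}-1-phenyl-1H-tetrazole | c1ccccc1-n1nnnc1SC[C@H](C)CBr
F11 | step 20 | 5-{[(2S)-3-bromo-2-methylpropyl]sulfonyl}-1-phenyl-1H-tetrazole | c1ccccc1-n1nnnc1S(=O)(=O)C[C@H](C)CBr
F12 | step 20 | 5-{[(2R)-2-methyl-3-[(1-phenyl-1H-tetrazol-5-yl)sulfonyl]propyl]sulfanyl}-1-phenyl-1H-tetrazole | c1ccccc1-n1nnnc1S(=O)(=O)C[C@H](C)CSc1nnnn1-c1ccccc1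
F13 | step 20 | methyl (2R)-2-[(3S,6S)-6-methyl-6-[(2E,4S)-4-methyl-5-[(1-phenyl-1H-tetrazol-5-yl)sulfanyl]pent-2-en-1-yl]-1,2-dioxan-3-yl]propanoate | COC(=O)[C@H](C)[C@@H]1CC[C@@](C)(C/C=C/[C@H](C)CSc2nnnn2-c2ccccc2)OO1
F14 | step 20 | methyl (2R)-2-[(3S,6S)-6-methyl-6-[(2E,4S)-4-methyl-5-[(1-phenyl-1H-tetrazol-5-yl)sulfonyl]pent-2-en-1-yl]-1,2-dioxan-3-yl]propanoate | COC(=O)[C@H](C)[C@@H]1CC[C@@](C)(C/C=C/[C@H](C)CS(=O)(=O)c2nnnn2-c2ccccc2)OO1
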